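| setting | alpha | flask |
|---|---|---|
| starting material | 0.20 M | 0.20 M |
| coupling partner | 4 equiv | 4.00 equiv |
| initiator | 5 mol% | 5 mol% |
| remark | the very flask that is asked about, followed so far |  |
| time |  | 3.0 h |

alpha run (percent of the starting material charged)

| time / min | product / % |
|---|---|
| 3.00 | 2.0 |
| 5.00 | 2.4 |
| 10.0 | 5.0 |
| 20.0 | 9.8 |
| 40.0 | 22.3 |

(standard deviation of a reading: 1 percentage point)

* which holds at 3.0 h: what has brought the reaction to rest, or that it has not come to rest (all of the starting material has reacted / it is still moving / forward and back rates have come level / the coupling partner has run out first)
* product at 3.0 h, in percent of the starting material charged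

- the numbers in the tables scatter by 1 percentage point (one standard deviation)
- the reaction counts as stopped when no species that holds the starting material changes by six tenths of a point or more over the second half of the time

- The alpha flask holds 0.20 M of starting material and 4 equiv of coupling partner, and product is counted against the starting material, so that charge is the ceiling for product.
- One way forward is a straight line: the reading of 22.3% at 40.0 min, run on at its own slope, reaches 100% at 3.0 h.
- The other way follows one molecule of starting material. Taking −ln(1 − y)/t for product fraction y at time t, the reading at 20.0 min gives 0.00516 min⁻¹ and the reading at 40.0 min gives 0.00631 min⁻¹. With a scatter of 1 percentage point neither is preferred, so their mean is carried: 0.00573 min⁻¹. This is k, the chance per minute that a molecule still unreacted becomes product, a pseudo-first-order constant as a working assumption.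
- That chance gives 64.4% at 3.0 h, with 24 points gained over the second half of the time, so this reckoning has the flask still moving.
- The two ways part, and the line is judged to cheat: it keeps its rate while the molecules are consumed, and the readings stop too early to show any slowing.
- The forecast says it is still moving and gives 65%, a figure of its own, not the 64.4% reckoned here, and holds that “The partner cannot run out, and nothing in the data shows an equilibrium ceiling”.
- At 3.0 h the flask gives 65.0%, and it is still moving.

    initiator → 2 initiating radical (k = 9.80 × 10⁻⁴ min⁻¹)
    starting material + initiating radical → capped initiator + first chain carrier (k = 2.40 × 10⁵ M⁻¹ s⁻¹)
    coupling partner + first chain carrier → product + second chain carrier (k = 84000 M⁻¹ min⁻¹)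
    starting material + second chain carrier → by-product + first chain carrier (k = 11000 M⁻¹ s⁻¹)
    2 second chain carrier → ended chains A (k = 3.00 × 10⁷ M⁻¹ s⁻¹)
    2 first chain carrier → ended chains B (k = 6.70 × 10⁸ M⁻¹ s⁻¹)
    starting material ⇌ dormant form (K = 3.10, k = 0.0770 min⁻¹)

- On the same measure, the product of this flask at 3.0 h stands for 0.00583 min⁻¹, against 0.00573 min⁻¹ for k. The main reason that product stops short of the charge at 3.0 h is the pairing of first chain carriers into ended chains B: the same flask without that step gives 84.7%, a gain of 20 points.
- A figure reckoned in this way is wrong where k moves, and a neighbour flask shows it moving: 0.050 M of starting material, with the equivalents, the loading and the time held, so that every charge is lower together. An unchanged k gives 64.4% for that neighbour flask. It computes to 37.8%, which stands for 0.00263 min⁻¹, about half of k.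

Readings and results were computed for substances that don't exist; noise was put on by code.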